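**Plan**
Cuts, in retrosynthetic order: the two MOM O–CH2 bonds (O5, O3'); O1–C2 and C3–OH of ring C, back to a 2'-hydroxychalcone; C4a–C5 of ring A, back to a 6-acylmethylpyran-2-one; C4–C4a; the prenyl bonds at C6 and C8; the C2=C3 alkene of the ring-B arm.
Enabling feature: in ring A the oxygen-bearing C5, C7 and C8a alternate with the carbon-substituted C6, C8 and C4a, and C4a carries the C4 carbonyl. This is a linear C5-to-C4 tetraketide closed between C4a and C5, and its C5–C8a segment can be stored as a 4-methoxypyran-2-one.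
Forward order: ring B is bought. The pyranone is dibrominated and diprenylated, joined to the ring-B arm at C4–C4a and refolded into ring A (step 6); ring C closes last (step 8).
Stereochemistry: the target has no stereocentre. The E-enone comes from a Horner–Wadsworth–Emmons reaction and is consumed in ring C. The cis placement of C5 and C8 across C6=C7 that the folding needs is inherited from the pyranone ring.

Key step: step 6

Remark: all intermediates carry the atom numbering of the flavonol (O1, C2–C4, C4a, C5–C8, C8a, primed ring B); intermediates with transient stereocentres are racemic, and where configuration is written one enantiomer is drawn.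

Step 1
Reactants: 1 4-methoxy-6-methylpyran-2-one
Product: 2 3,5-dibromo-4-methoxy-6-methylpyran-2-one
Conditions: NBS (2.4 equiv), MeCN, dark, 25 to 60 °C
Reagents that add atoms: N-bromosuccinimide, O=C1CCC(=O)N1Br
Why: Electrophilic bromination of an electron-rich heterocycle, in which C3 and C5 are the nucleophilic β-carbons of the enol ether and enol lactone units and the only ring C–H positions, while a polar solvent without light or initiator keeps the reaction ionic and spares the 6-methyl group.

Step 2
Reactants: 2 3,5-dibromo-4-methoxy-6-methylpyran-2-one; 3 tributyl(3-methylbut-2-enyl)stannane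
Product: 4 4-methoxy-6-methyl-3,5-bis(3-methylbut-2-enyl)pyran-2-one
Conditions: 3 (2.6 equiv), Pd(PPh3)4 (10 mol %), DMF, 100 °C, argon
Reagents that add atoms: none
Why: Twofold Stille coupling, in which zerovalent palladium inserts into both C(sp2)–Br bonds of the bromopyranone, a halide class on which such couplings are established, and reductive elimination at the unsubstituted terminus of the dimethylallyl ligand should give the linear prenyl groups as it does with aryl bromides.

Step 3
Reactants: 5 isovanillin (3-hydroxy-4-methoxybenzaldehyde)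
Product: 6 4-methoxy-3-(methoxymethoxy)benzaldehyde
Conditions: MOMCl (1.3 equiv), i-Pr2NEt (2 equiv), CH2Cl2, 0 °C to rt
Reagents that add atoms: chloromethyl methyl ether, COCCl
Why: Williamson-type O-alkylation of the phenol by the reactive α-chloro ether gives an acetal that withstands every basic and oxidative step up to step 8.

Step 4
Reactants: 6 4-methoxy-3-(methoxymethoxy)benzaldehyde; 7 diethyl {2-[methoxy(methyl)amino]-2-oxoethyl}phosphonate
Product: 8 (E)-N-methoxy-3-[4-methoxy-3-(methoxymethoxy)phenyl]-N-methylprop-2-enamide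
Conditions: NaH (1.2 equiv), THF, 0 °C to rt
Reagents that add atoms: none
Why: Horner–Wadsworth–Emmons olefination, in which the stabilised phosphonoacetamide anion adds reversibly to the aromatic aldehyde and the faster collapse of the anti adduct sets the E double bond.

Step 5
Reactants: 4 4-methoxy-6-methyl-3,5-bis(3-methylbut-2-enyl)pyran-2-one; 8 (E)-N-methoxy-3-[4-methoxy-3-(methoxymethoxy)phenyl]-N-methylprop-2-enamide
Product: 10 4-methoxy-6-{(E)-4-[4-methoxy-3-(methoxymethoxy)phenyl]-2-oxobut-3-enyl}-3,5-bis(3-methylbut-2-enyl)pyran-2-one, via lithiated pyranone 9 (not isolated)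
Conditions: LiN(SiMe3)2 (2.1 equiv), THF, −78 °C; then 8, −78 to −30 °C; AcOH quench
Reagents that add atoms: none
Why: Vinylogous deprotonation followed by a Weinreb ketone synthesis, since with C3 blocked the 6-methyl group is the only site whose anion is conjugated through the ring to the lactone carbonyl, and the N-methoxy-N-methylamide takes up this anion once and at its carbonyl carbon, which avoids the conjugate addition and proton-transfer losses expected of a cinnamate ester.

Step 6
Reactants: 10 4-methoxy-6-{(E)-4-[4-methoxy-3-(methoxymethoxy)phenyl]-2-oxobut-3-enyl}-3,5-bis(3-methylbut-2-enyl)pyran-2-one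
Product: 12 (E)-1-[2,6-dihydroxy-4-methoxy-3,5-bis(3-methylbut-2-enyl)phenyl]-3-[4-methoxy-3-(methoxymethoxy)phenyl]prop-2-en-1-one, via open-chain diketo ester 11 (not isolated)
Conditions: Mg(OMe)2 (4 equiv), MeOH, reflux, argon; then cold 1 M HCl
Reagents that add atoms: none
Why: Mg(OMe)2 first turns the C4a methylene of 10 into its magnesium enolate, methoxide then adds to the lactone carbonyl (future C5) and the bond from C5 to the ring oxygen breaks, giving the open-chain methyl ester 11 as a chelated β-diketonate; its central carbon C4a attacks the ester carbonyl, methoxide leaves and two enolisations aromatise ring A. The closest known reaction is the magnesium methoxide recyclisation of 6-(2-oxoalkyl)-4-methoxypyran-2-ones, which are masked 3,5,7-triketo esters, to acylphloroglucinol monomethyl ethers, an intramolecular Claisen (Dieckmann-type) condensation. Ring A closes in the 6-exo-trig mode at the ester carbonyl and this forms the C4a–C5 bond. No stereocentre is created, because the C8 centre of 11 is transient and vanishes on aromatisation and the E-enone is not touched. The selectivity needed is Claisen against aldol folding: C6 is a fully substituted enol-ether carbon without hydrogen and cannot act as nucleophile in a C6-to-C4 aldol closure, C7 is masked as its methyl enol ether, and the chelated diketonate lowers the electrophilicity of C4 and C8a while it makes C4a the carbanion. The C6=C7 double bond keeps the geometry it had in the ring, with C5 and C8 cis (formally E, because OMe outranks carbon), so the ester lies next to C4a, and aromatisation makes the closure irreversible whereas relactonisation and additions to the enone are reversible.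

Step 7
Reactants: 12 (E)-1-[2,6-dihydroxy-4-methoxy-3,5-bis(3-methylbut-2-enyl)phenyl]-3-[4-methoxy-3-(methoxymethoxy)phenyl]prop-2-en-1-one
Product: 13 (E)-1-[2-hydroxy-4-methoxy-6-(methoxymethoxy)-3,5-bis(3-methylbut-2-enyl)phenyl]-3-[4-methoxy-3-(methoxymethoxy)phenyl]prop-2-en-1-one
Conditions: MOMCl (1.1 equiv), i-Pr2NEt (1.5 equiv), CH2Cl2, 0 °C
Reagents that add atoms: chloromethyl methyl ether, COCCl
Why: Selective mono-O-alkylation of a chelated 2,6-dihydroxyaryl ketone, in which the two hydroxyls are equivalent so that either gives 13, the remaining one is then locked in a hydrogen bond to the carbonyl and stops reacting, and the cap suppresses both the easy chalcone-to-flavanone drift and the doubly charged, unreactive enone in the next step.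

Step 8
Reactants: 13 (E)-1-[2-hydroxy-4-methoxy-6-(methoxymethoxy)-3,5-bis(3-methylbut-2-enyl)phenyl]-3-[4-methoxy-3-(methoxymethoxy)phenyl]prop-2-en-1-one
Product: 15 3-hydroxy-7-methoxy-5-(methoxymethoxy)-2-[4-methoxy-3-(methoxymethoxy)phenyl]-6,8-bis(3-methylbut-2-enyl)chromen-4-one, via trans-dihydroflavonol 14 (not isolated)
Conditions: 30 % aq H2O2, 2 M aq NaOH, MeOH–THF, 0 °C to rt; then AcOH to pH 6
Reagents that add atoms: hydrogen peroxide, OO
Why: Algar–Flynn–Oyamada reaction, in which hydroperoxide attacks only the electron-poor enone, the 2'-phenoxide closes ring C at the β-carbon C2 to give 14, whose two centres are erased when more peroxide dehydrogenates it to the flavonol, and the nucleophilic oxidant leaves the electron-rich prenyl alkenes alone, as known for 6'-alkoxy-3'-prenyl-2'-hydroxychalcones.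

Step 9
Reactants: 15 3-hydroxy-7-methoxy-5-(methoxymethoxy)-2-[4-methoxy-3-(methoxymethoxy)phenyl]-6,8-bis(3-methylbut-2-enyl)chromen-4-one
Product: 16 3,5-dihydroxy-2-(3-hydroxy-4-methoxyphenyl)-7-methoxy-6,8-bis(3-methylbut-2-enyl)chromen-4-one
Conditions: 3 M aq HCl (cat.), MeOH–THF, 45 °C
Reagents that add atoms: none
Why: Acid-catalysed acetal methanolysis removes both aryl MOM ethers, the peri 5-O-MOM fastest, under conditions used on C-prenylated flavonoids, and the freed 5-OH is held in a hydrogen bond to C4=O so that chroman formation with the 6-prenyl group should stay slow.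

**Compound list**
1 | 4-methoxy-6-methylpyran-2-one | COc1cc(C)oc(=O)c1 | starting material
2 | 3,5-dibromo-4-methoxy-6-methylpyran-2-one | COc1c(Br)c(C)oc(=O)c1Br | intermediate
3 | tributyl(3-methylbut-2-enyl)stannane | CCCC[Sn](CCCC)(CCCC)CC=C(C)C | starting material
4 | 4-methoxy-6-methyl-3,5-bis(3-methylbut-2-enyl)pyran-2-one | COc1c(CC=C(C)C)c(C)oc(=O)c1CC=C(C)C | intermediate
5 | isovanillin (3-hydroxy-4-methoxybenzaldehyde) | COc1ccc(C=O)cc1O | starting material
6 | 4-methoxy-3-(methoxymethoxy)benzaldehyde | COCOc1cc(C=O)ccc1OC | intermediate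
7 | diethyl {2-[methoxy(methyl)amino]-2-oxoethyl}phosphonate | CCOP(=O)(CC(=O)N(C)OC)OCC | starting material
8 | (E)-N-methoxy-3-[4-methoxy-3-(methoxymethoxy)phenyl]-N-methylprop-2-enamide | CON(C)C(=O)/C=C/c1ccc(OC)c(OCOC)c1 | intermediate
9 | 6-(lithiomethyl)-4-methoxy-3,5-bis(3-methylbut-2-enyl)pyran-2-one | [Li]Cc1oc(=O)c(CC=C(C)C)c(OC)c1CC=C(C)C | intermediate
10 | 4-methoxy-6-{(E)-4-[4-methoxy-3-(methoxymethoxy)phenyl]-2-oxobut-3-enyl}-3,5-bis(3-methylbut-2-enyl)pyran-2-one | O=c1oc(CC(=O)/C=C/c2ccc(OC)c(OCOC)c2)c(CC=C(C)C)c(OC)c1CC=C(C)C | intermediate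
11 | methyl (2E,8E)-3-methoxy-9-[4-methoxy-3-(methoxymethoxy)phenyl]-2,4-bis(3-methylbut-2-enyl)-5,7-dioxonona-2,8-dienoate (racemic at chain C4, present as its magnesium enolate) | COC(=O)/C(CC=C(C)C)=C(OC)\C(CC=C(C)C)C(=O)CC(=O)/C=C/c1ccc(OC)c(OCOC)c1 | intermediate
12 | (E)-1-[2,6-dihydroxy-4-methoxy-3,5-bis(3-methylbut-2-enyl)phenyl]-3-[4-methoxy-3-(methoxymethoxy)phenyl]prop-2-en-1-one | COc1ccc(/C=C/C(=O)c2c(O)c(CC=C(C)C)c(OC)c(CC=C(C)C)c2O)cc1OCOC | intermediate
13 | (E)-1-[2-hydroxy-4-methoxy-6-(methoxymethoxy)-3,5-bis(3-methylbut-2-enyl)phenyl]-3-[4-methoxy-3-(methoxymethoxy)phenyl]prop-2-en-1-one | COc1ccc(/C=C/C(=O)c2c(O)c(CC=C(C)C)c(OC)c(CC=C(C)C)c2OCOC)cc1OCOC | intermediate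
14 | rac-(2R,3R)-3-hydroxy-7-methoxy-5-(methoxymethoxy)-2-[4-methoxy-3-(methoxymethoxy)phenyl]-6,8-bis(3-methylbut-2-enyl)-2,3-dihydrochromen-4-one | COc1ccc(cc1OCOC)[C@@H]2[C@H](C(=O)c3c(OCOC)c(CC=C(C)C)c(OC)c(CC=C(C)C)c3O2)O | intermediate
15 | 3-hydroxy-7-methoxy-5-(methoxymethoxy)-2-[4-methoxy-3-(methoxymethoxy)phenyl]-6,8-bis(3-methylbut-2-enyl)chromen-4-one | COc1ccc(cc1OCOC)-c1oc2c(CC=C(C)C)c(OC)c(CC=C(C)C)c(OCOC)c2c(=O)c1O | intermediate
16 | 3,5-dihydroxy-2-(3-hydroxy-4-methoxyphenyl)-7-methoxy-6,8-bis(3-methylbut-2-enyl)chromen-4-one (CNP0261856.0) | COc1ccc(-c2oc3c(CC=C(C)C)c(OC)c(CC=C(C)C)c(O)c3c(=O)c2O)cc1O | target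

**Step count and risks**
Total steps: 9. Longest linear sequence: 7 (steps 1, 2, 5, 6, 7, 8, 9, from compound 1).

Step 6. Methoxide may fail to open the fully substituted lactone once the side chain is deprotonated. The opened chain may also be drained by retro-Claisen loss of the cinnamoyl unit or by oxa-Michael closure of the diketone enol onto the styryl enone, and the chalcone may drift to its flavanone on work-up. The fallback buys ring A instead of folding it; it sets out from 6 and comes back at 13. Commercial 2,4,6-trihydroxyacetophenone is C-prenylated twice with prenyl bromide in cold aqueous KOH to give 1-[2,4,6-trihydroxy-3,5-bis(3-methylbut-2-enyl)phenyl]ethanone F1. One equivalent of Me2SO4 with K2CO3 in acetone methylates the non-chelated, most acidic 4-OH to give 1-[2,6-dihydroxy-4-methoxy-3,5-bis(3-methylbut-2-enyl)phenyl]ethanone F2. MOMCl and i-Pr2NEt cap one of the two equivalent hydroxyls to give 1-[2-hydroxy-4-methoxy-6-(methoxymethoxy)-3,5-bis(3-methylbut-2-enyl)phenyl]ethanone F3. Claisen–Schmidt condensation of this ketone with 6 (KOH, EtOH, rt) gives 13.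

Step 8. The 6'-OMOM and 5'-prenyl groups twist the aroyl unit, so the phenoxide may close at the α-carbon to a five-membered ring instead of at C2. Peroxide addition may also be slow enough for oxidative degradation of ring A to compete. The fallback separates epoxidation from ring closure; it sets out from 13 and comes back at 16. NaH and MOMCl in DMF cap the chelated hydroxyl to give (E)-1-[4-methoxy-2,6-bis(methoxymethoxy)-3,5-bis(3-methylbut-2-enyl)phenyl]-3-[4-methoxy-3-(methoxymethoxy)phenyl]prop-2-en-1-one F4. Weitz–Scheffer epoxidation (H2O2, NaOH, MeOH) gives racemic trans-[4-methoxy-2,6-bis(methoxymethoxy)-3,5-bis(3-methylbut-2-enyl)phenyl]{3-[4-methoxy-3-(methoxymethoxy)phenyl]oxiran-2-yl}methanone F5. HCl in MeOH removes the three MOM ethers, and a freed phenol opens the epoxide at its benzylic carbon with inversion to give rac-(2R,3R)-3,5-dihydroxy-2-(3-hydroxy-4-methoxyphenyl)-7-methoxy-6,8-bis(3-methylbut-2-enyl)-2,3-dihydrochromen-4-one F6. Alkaline H2O2, which does not touch the prenyl groups, dehydrogenates this dihydroflavonol to 16.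

Step 5. The stabilised and hindered anion 9 may add too slowly to the amide, so that self-condensation, base-induced breakdown of the N–OMe unit or conjugate addition take over. The fallback replaces acylation by addition to an aldehyde and oxidation; it sets out from 6 and 4 and comes back at 10. Wittig reaction of 6 with Ph3P=CHCHO in toluene gives (E)-3-[4-methoxy-3-(methoxymethoxy)phenyl]prop-2-enal F7. Anion 9, made from 4 as in step 5, adds 1,2 to this enal at −78 °C to give racemic 6-{(E)-2-hydroxy-4-[4-methoxy-3-(methoxymethoxy)phenyl]but-3-enyl}-4-methoxy-3,5-bis(3-methylbut-2-enyl)pyran-2-one F8. MnO2 in CH2Cl2 oxidises the allylic alcohol to 10.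

**Further compounds**
F1 | step 6 | 1-[2,4,6-trihydroxy-3,5-bis(3-methylbut-2-enyl)phenyl]ethanone | CC(=O)c1c(O)c(CC=C(C)C)c(O)c(CC=C(C)C)c1O
F2 | step 6 | 1-[2,6-dihydroxy-4-methoxy-3,5-bis(3-methylbut-2-enyl)phenyl]ethanone | CC(=O)c1c(O)c(CC=C(C)C)c(OC)c(CC=C(C)C)c1O
F3 | step 6 | 1-[2-hydroxy-4-methoxy-6-(methoxymethoxy)-3,5-bis(3-methylbut-2-enyl)phenyl]ethanone | CC(=O)c1c(O)c(CC=C(C)C)c(OC)c(CC=C(C)C)c1OCOC
F4 | step 8 | (E)-1-[4-methoxy-2,6-bis(methoxymethoxy)-3,5-bis(3-methylbut-2-enyl)phenyl]-3-[4-methoxy-3-(methoxymethoxy)phenyl]prop-2-en-1-one | COc1ccc(/C=C/C(=O)c2c(OCOC)c(CC=C(C)C)c(OC)c(CC=C(C)C)c2OCOC)cc1OCOC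
F5 | step 8 | racemic trans-[4-methoxy-2,6-bis(methoxymethoxy)-3,5-bis(3-methylbut-2-enyl)phenyl]{3-[4-methoxy-3-(methoxymethoxy)phenyl]oxiran-2-yl}methanone, (2R,3S) enantiomer drawn | COCOc1c(CC=C(C)C)c(OC)c(CC=C(C)C)c(OCOC)c1C(=O)[C@@H]1O[C@H]1c1ccc(OC)c(OCOC)c1
F6 | step 8 | rac-(2R,3R)-3,5-dihydroxy-2-(3-hydroxy-4-methoxyphenyl)-7-methoxy-6,8-bis(3-methylbut-2-enyl)-2,3-dihydrochromen-4-one | COc1ccc(cc1O)[C@@H]2[C@H](C(=O)c3c(O)c(CC=C(C)C)c(OC)c(CC=C(C)C)c3O2)O
F7 | step 5 | (E)-3-[4-methoxy-3-(methoxymethoxy)phenyl]prop-2-enal | COCOc1cc(/C=C/C=O)ccc1OC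
F8 | step 5 | racemic 6-{(E)-2-hydroxy-4-[4-methoxy-3-(methoxymethoxy)phenyl]but-3-enyl}-4-methoxy-3,5-bis(3-methylbut-2-enyl)pyran-2-one | O=c1oc(CC(O)/C=C/c2ccc(OC)c(OCOC)c2)c(CC=C(C)C)c(OC)c1CC=C(C)C
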